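The target is the 3,4-dimethoxybenzoate of a trans-fused daucane diol (numbering: C1 angular quaternary carbon, C4 isopropyl carbinol, C5 ring-fusion CH, C6 acyloxy carbon). Everything rests on opening the five-membered ring at C2–C3, the only cyclopentane bond that lies between both fully substituted carbons (C1 and C4) and carries no stereochemistry. Ring-closing metathesis closes this ring in one operation on a preformed cycloheptene; its precursor bears a vinyl group on C1 and, trans to it on C5, the tertiary carbinol C4 with a second vinyl group. All four stereocentres are set beforehand: C6 from the chiral pool, C5 and C1 by a chelated dianion Claisen rearrangement, C4 by Felkin–Anh addition.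

Key step: step 9

Remark: daucane numbering is used for all intermediates: C1 (methyl-bearing quaternary carbon), C2 and C3 (the two CH2 groups of the five-membered ring), C4 (carbinol carbon with isopropyl), C5 (ring-fusion CH), C6 (oxygen-bearing CH), C7, C8 (methyl-bearing alkene carbon), C9 and C10 (seven-membered ring).

Step 1
Reactants: 1 pent-1-en-4-yne
Product: 4 (2E)-3-methylhexa-2,5-dien-1-ol, via alkenyldimethylalane 2 (not isolated), via lithium alkenylaluminate 3 (not isolated)
Conditions: Me3Al, Cp2ZrCl2 (20 mol%), CH2Cl2, 0 to 23 °C; evaporation; n-BuLi, hexane, 0 °C; (CH2O)n, THF, 23 °C; H2O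
Reagents that add atoms: trimethylaluminium C[Al](C)C; paraformaldehyde (as formaldehyde) C=O
Why: Negishi carboalumination adds methyl and aluminium syn across the terminal alkyne (methyl to the internal carbon) and the derived aluminate is hydroxymethylated with retention, which fixes the E geometry, while the terminal alkene is carbometallated far more slowly and should stay untouched.

Step 2
Reactants: 5 ethyl (3S)-4-chloro-3-hydroxybutanoate
Product: 6 ethyl 2-[(2S)-oxiran-2-yl]acetate
Conditions: Ag2O, 1,2-dimethoxyethane, 60 °C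
Reagents that add atoms: none
Why: Intramolecular Williamson etherification (SN2 displacement of the primary chloride by the neighbouring hydroxyl, assisted by silver) closes the epoxide without touching the stereocentre, and the non-basic oxide should avoid elimination to the crotonate.

Step 3
Reactants: 6 ethyl 2-[(2S)-oxiran-2-yl]acetate
Product: 7 ethyl (3R)-3-hydroxy-5-methylhex-5-enoate
Conditions: isopropenylMgBr, CuI (10 mol%), THF, −40 °C; H2O
Reagents that add atoms: isopropenylmagnesium bromide CC(=C)[Mg]Br
Why: Copper-catalysed Grignard opening of a terminal epoxide (SN2 at the unsubstituted carbon) should outrun addition to the ester at low temperature, and the carbinol carbon is not involved, so its configuration is retained (the descriptor changes only through the priority rules).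

Step 4
Reactants: 7 ethyl (3R)-3-hydroxy-5-methylhex-5-enoate; 4 (2E)-3-methylhexa-2,5-dien-1-ol
Product: 8 (2E)-3-methylhexa-2,5-dien-1-yl (3R)-3-hydroxy-5-methylhex-5-enoate
Conditions: Ti(OEt)4 (10 mol%), 4 (1.5 equiv), toluene, 100 °C, EtOH distilled off
Reagents that add atoms: none
Why: Titanate-mediated transesterification is neutral, tolerates the free β-hydroxyl and is driven by removal of ethanol.

Step 5
Reactants: 8 (2E)-3-methylhexa-2,5-dien-1-yl (3R)-3-hydroxy-5-methylhex-5-enoate
Product: 10 (2R,3R)-3-hydroxy-5-methyl-2-[(3R)-3-methylhexa-1,5-dien-3-yl]hex-5-enoic acid, via dilithium enolate alkoxide 9 (not isolated)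
Conditions: LDA (2.3 equiv), THF, −78 °C, then 23 to 50 °C; aq. HCl
Reagents that add atoms: none
Why: Dianionic ester-enolate Claisen rearrangement (Ireland–Claisen type [3,3] shift): the lithium chelate between alkoxide and enolate oxygens fixes the enolate geometry (C6 cis to O–Li) and directs the allyl unit to the enolate face anti to the C7 chain, as in Fráter–Seebach alkylation, which sets C5 anti to the C6 hydroxyl, while the chair transition state with the E alkene (methyl axial, allyl equatorial) sets the quaternary C1.

Step 6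
Reactants: 10 (2R,3R)-3-hydroxy-5-methyl-2-[(3R)-3-methylhexa-1,5-dien-3-yl]hex-5-enoic acid
Product: 12 (4R,5R)-5-hydroxy-2,7-dimethyl-4-[(3R)-3-methylhexa-1,5-dien-3-yl]oct-7-en-3-one, via trilithium gem-diolate 11 (not isolated)
Conditions: i-PrLi (4 equiv), Et2O, −78 to 0 °C; cold buffered H2O
Reagents that add atoms: isopropyllithium [Li]C(C)C
Why: Addition of an alkyllithium to a lithium carboxylate stops at the stable gem-diolate, which releases the ketone only on work-up, so no tertiary alcohol should form and C5, not enolised in the polyanion, should keep its configuration.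

Step 7
Reactants: 12 (4R,5R)-5-hydroxy-2,7-dimethyl-4-[(3R)-3-methylhexa-1,5-dien-3-yl]oct-7-en-3-one
Product: 13 1-[(1R,2R,7R)-7-ethenyl-2-hydroxy-4,7-dimethylcyclohept-4-en-1-yl]-2-methylpropan-1-one
Conditions: second-generation Grubbs catalyst (5 mol%), CH2Cl2 (0.005 M), 40 °C
Reagents that add atoms: none
Why: Ring-closing metathesis: the ruthenium carbene loads on the unhindered allyl group and closes the seven-membered ring onto the 2-methylallyl group as the trisubstituted C8=C9 alkene, whereas the vinyl group on the quaternary carbon is too hindered to initiate and could only give a cyclobutene with the allyl-derived carbene.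

Step 8
Reactants: 13 1-[(1R,2R,7R)-7-ethenyl-2-hydroxy-4,7-dimethylcyclohept-4-en-1-yl]-2-methylpropan-1-one
Product: 14 (1R,6R,7R)-6-ethenyl-7-[(3S)-3-hydroxy-4-methylpent-1-en-3-yl]-3,6-dimethylcyclohept-3-en-1-ol
Conditions: vinylMgBr (3 equiv), LaCl3·2LiCl (1.1 equiv), THF, −78 to 0 °C; H2O
Reagents that add atoms: vinylmagnesium bromide C=C[Mg]Br
Why: Lanthanum-promoted Grignard 1,2-addition suppresses enolisation of the hindered ketone, and both the Felkin–Anh model and the chelate model (C6 alkoxide) place the incoming vinyl group anti to the bulky quaternary C1 substituent of C5, which sets C4 with the configuration of the target (the opposite of what addition of isopropyl to a ring ketone would be expected to give).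

Step 9
Reactants: 14 (1R,6R,7R)-6-ethenyl-7-[(3S)-3-hydroxy-4-methylpent-1-en-3-yl]-3,6-dimethylcyclohept-3-en-1-ol
Product: 15 (3S,3aR,4R,8aR)-6,8a-dimethyl-3-(propan-2-yl)-3,3a,4,5,8,8a-hexahydroazulene-3,4-diol
Conditions: second-generation Hoveyda–Grubbs catalyst (10 mol%), toluene (0.005 M), 80 °C, argon purge
Reagents that add atoms: none
Why: Ring-closing olefin metathesis by the Chauvin mechanism: the ruthenium carbene loads on the vinyl group of the tertiary allylic carbinol (C3, helped by the free C4 hydroxyl), forms a ruthenacyclobutane with the vinyl group on quaternary C1 and releases ethene. The closest known reaction type is the metathesis closure of hindered hepta-1,6-dienes to cyclopentenes, including trans-fused ones of the steroid ring D 16-ene kind. The five-membered ring is closed by joining the two internal vinyl carbons as the C2=C3 alkene, an entropically easy five-ring metathesis closure on a 1,2-trans-disubstituted cycloheptene. No stereocentre is formed; the trans ring fusion and the C4 configuration are carried over from 14, whose two alkene-bearing arms are trans and pseudo-equatorial and so within reach of each other. The step needs chemoselectivity against the trisubstituted C8=C9 ring alkene and against intermolecular metathesis: the former should be inert to the carbene under these conditions, and the latter is held back by the poor cross-metathesis reactivity of both neopentyl-type vinyl groups and by high dilution.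

Step 10
Reactants: 15 (3S,3aR,4R,8aR)-6,8a-dimethyl-3-(propan-2-yl)-3,3a,4,5,8,8a-hexahydroazulene-3,4-diol; 16 3,4-dimethoxybenzoyl chloride
Product: 17 (3S,3aR,4R,8aR)-3-hydroxy-6,8a-dimethyl-3-(propan-2-yl)-3,3a,4,5,8,8a-hexahydroazulen-4-yl 3,4-dimethoxybenzoate
Conditions: Et3N, DMAP (20 mol%), CH2Cl2, 0 to 23 °C
Reagents that add atoms: none
Why: DMAP-catalysed acylation (nucleophilic acyl transfer) should esterify only the secondary C6 hydroxyl, the tertiary allylic C4 hydroxyl being too hindered to react.

Step 11
Reactants: 17 (3S,3aR,4R,8aR)-3-hydroxy-6,8a-dimethyl-3-(propan-2-yl)-3,3a,4,5,8,8a-hexahydroazulen-4-yl 3,4-dimethoxybenzoate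
Product: 18 (3R,3aR,4R,8aS)-3-hydroxy-6,8a-dimethyl-3-(propan-2-yl)-1,2,3,3a,4,5,8,8a-octahydroazulen-4-yl 3,4-dimethoxybenzoate
Conditions: H2 (1 atm), [Rh(nbd)(dppb)]BF4 (5 mol%), CH2Cl2, 23 °C
Reagents that add atoms: none
Why: Hydroxyl-directed homogeneous hydrogenation with a cationic rhodium–diphosphine catalyst should deliver hydrogen to the disubstituted C2=C3 alkene bound next to the C4 hydroxyl, while the trisubstituted C8=C9 alkene, which has no free hydroxyl nearby once C6 is esterified, and the aryl ester are left alone; no stereocentre is formed.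

Compound list
1 | pent-1-en-4-yne | C#CCC=C | starting material
2 | dimethyl[(1E)-2-methylpenta-1,4-dien-1-yl]alane | C=CC/C(C)=C/[Al](C)C | intermediate
3 | lithium butyl(dimethyl)[(1E)-2-methylpenta-1,4-dien-1-yl]aluminate | [Li+].C=CC/C(C)=C/[Al-](C)(C)CCCC | intermediate
4 | (2E)-3-methylhexa-2,5-dien-1-ol | C=CC/C(C)=C/CO | intermediate
5 | ethyl (3S)-4-chloro-3-hydroxybutanoate | CCOC(=O)C[C@H](O)CCl | starting material
6 | ethyl 2-[(2S)-oxiran-2-yl]acetate | CCOC(=O)C[C@H]1CO1 | intermediate
7 | ethyl (3R)-3-hydroxy-5-methylhex-5-enoate | CCOC(=O)C[C@H](O)CC(C)=C | intermediate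
8 | (2E)-3-methylhexa-2,5-dien-1-yl (3R)-3-hydroxy-5-methylhex-5-enoate | C=CC/C(C)=C/COC(=O)C[C@H](O)CC(C)=C | intermediate
9 | dilithium enolate alkoxide of 8 (enolate O–Li cis to C6, lithium bridging both oxygens) | [Li+].[Li+].C=CC/C(C)=C/CO/C([O-])=C/[C@H]([O-])CC(C)=C | intermediate
10 | (2R,3R)-3-hydroxy-5-methyl-2-[(3R)-3-methylhexa-1,5-dien-3-yl]hex-5-enoic acid | OC(=O)[C@@H]([C@H](O)CC(C)=C)[C@@](C)(C=C)CC=C | intermediate
11 | trilithium gem-diolate alkoxide from 10 and isopropyllithium | [Li+].[Li+].[Li+].CC(C)C([O-])([O-])[C@@H]([C@H]([O-])CC(C)=C)[C@@](C)(C=C)CC=C | intermediate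
12 | (4R,5R)-5-hydroxy-2,7-dimethyl-4-[(3R)-3-methylhexa-1,5-dien-3-yl]oct-7-en-3-one | CC(C)C(=O)[C@@H]([C@H](O)CC(C)=C)[C@@](C)(C=C)CC=C | intermediate
13 | 1-[(1R,2R,7R)-7-ethenyl-2-hydroxy-4,7-dimethylcyclohept-4-en-1-yl]-2-methylpropan-1-one | CC(C)C(=O)[C@H]1[C@H](O)CC(C)=CC[C@]1(C)C=C | intermediate
14 | (1R,6R,7R)-6-ethenyl-7-[(3S)-3-hydroxy-4-methylpent-1-en-3-yl]-3,6-dimethylcyclohept-3-en-1-ol | CC(C)[C@](O)(C=C)[C@H]1[C@H](O)CC(C)=CC[C@]1(C)C=C | intermediate
15 | (3S,3aR,4R,8aR)-6,8a-dimethyl-3-(propan-2-yl)-3,3a,4,5,8,8a-hexahydroazulene-3,4-diol | O[C@@H]1CC(C)=CC[C@]2(C)C=C[C@@](O)(C(C)C)[C@@H]12 | intermediate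
16 | 3,4-dimethoxybenzoyl chloride | COc1ccc(C(=O)Cl)cc1OC | starting material
17 | (3S,3aR,4R,8aR)-3-hydroxy-6,8a-dimethyl-3-(propan-2-yl)-3,3a,4,5,8,8a-hexahydroazulen-4-yl 3,4-dimethoxybenzoate | COc1ccc(C(=O)O[C@@H]2CC(C)=CC[C@]3(C)C=C[C@@](O)(C(C)C)[C@@H]23)cc1OC | intermediate
18 | (3R,3aR,4R,8aS)-3-hydroxy-6,8a-dimethyl-3-(propan-2-yl)-1,2,3,3a,4,5,8,8a-octahydroazulen-4-yl 3,4-dimethoxybenzoate | COc1ccc(C(=O)O[C@@H]2CC(C)=CC[C@]3(C)CC[C@@](O)(C(C)C)[C@@H]23)cc1OC | target

Total step count: 11. Longest linear sequence: 10 steps (5 to 18, steps 2 to 11).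

Steps most likely to fail

Step 9 (key ring closure). Loading of the ruthenium carbene on either neopentyl-type vinyl group may be too slow, so that the catalyst decomposes or the diene oligomerises before the five-membered ring closes. The fallback is a relay ring-closing metathesis that sets out from 13 and comes back at 15. Allyl propargyl ether is hydrozirconated with Cp2Zr(H)Cl and iodinated to (1E)-1-iodo-3-(prop-2-en-1-yloxy)prop-1-ene F1. Iodine–lithium exchange with t-BuLi gives [(1E)-3-(prop-2-en-1-yloxy)prop-1-en-1-yl]lithium F2, which is added to ketone 13 with LaCl3·2LiCl in the same Felkin–Anh sense as in step 8 to give the relay diol (1R,6R,7R)-6-ethenyl-7-[(3S,4E)-3-hydroxy-2-methyl-6-(prop-2-en-1-yloxy)hex-4-en-3-yl]-3,6-dimethylcyclohept-3-en-1-ol F3. With the second-generation Grubbs catalyst the carbene should load on the unhindered allyl ether terminus, expel 2,5-dihydrofuran and thereby be delivered onto C3, from where it closes onto the C1 vinyl group to give 15.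

Step 5 (dianion Claisen rearrangement). The lithium dianion may fragment (loss of the allylic alkoxide) faster than it rearranges to the quaternary centre, or the chelate may give incomplete face selection. The fallback replaces substrate control by reagent control in a boron ester-enolate Claisen rearrangement; it sets out from 8 and comes back at 10. The hydroxyl of 8 is silylated (TBSCl, imidazole) to (2E)-3-methylhexa-2,5-dien-1-yl (3R)-3-[(tert-butyldimethylsilyl)oxy]-5-methylhex-5-enoate F4. Enolisation with (4S,5S)-2-bromo-1,3-bis(4-methylbenzenesulfonyl)-4,5-diphenyl-1,3,2-diazaborolidine and a tertiary amine at −78 °C gives the boron ketene acetal of F4 carrying the diazaborolidinyl group on the enolate oxygen F5; amine and solvent are chosen for the geometry with C6 cis to O–B. On warming F5 should rearrange through the same chair, the face now being chosen by the controller (its mirror image is taken if the pairing with C6 proves mismatched). Hydrolytic work-up gives (2R,3R)-3-[(tert-butyldimethylsilyl)oxy]-5-methyl-2-[(3R)-3-methylhexa-1,5-dien-3-yl]hex-5-enoic acid F6, and TBAF frees 10.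

Step 6 (acid to isopropyl ketone). The hindered dilithio carboxylate may be deprotonated at C5 or simply not attacked, which would return or epimerise the acid. The fallback is a Weinreb ketone synthesis that sets out from 10 and comes back at 12. Coupling of 10 with N,O-dimethylhydroxylamine hydrochloride (EDC, HOBt, N-methylmorpholine, CH2Cl2) gives (2R,3R)-3-hydroxy-N-methoxy-N,5-dimethyl-2-[(3R)-3-methylhexa-1,5-dien-3-yl]hex-5-enamide F7, whose magnesium chelate with excess i-PrMgCl (THF, 0 °C) should collapse to 12 on work-up.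

Further compounds
F1 | step 9 | (1E)-1-iodo-3-(prop-2-en-1-yloxy)prop-1-ene | I/C=C/COCC=C
F2 | step 9 | [(1E)-3-(prop-2-en-1-yloxy)prop-1-en-1-yl]lithium | [Li]/C=C/COCC=C
F3 | step 9 | (1R,6R,7R)-6-ethenyl-7-[(3S,4E)-3-hydroxy-2-methyl-6-(prop-2-en-1-yloxy)hex-4-en-3-yl]-3,6-dimethylcyclohept-3-en-1-ol | CC(C)[C@](O)(/C=C/COCC=C)[C@H]1[C@H](O)CC(C)=CC[C@]1(C)C=C
F4 | step 5 | (2E)-3-methylhexa-2,5-dien-1-yl (3R)-3-[(tert-butyldimethylsilyl)oxy]-5-methylhex-5-enoate | C=CC/C(C)=C/COC(=O)C[C@H](O[Si](C)(C)C(C)(C)C)CC(C)=C
F5 | step 5 | boron ketene acetal of F4 with the (4S,5S)-1,3-bis(4-methylbenzenesulfonyl)-4,5-diphenyl-1,3,2-diazaborolidin-2-yl group on the enolate oxygen (C6 cis to O–B) | C=CC/C(C)=C/CO/C(OB1N(S(=O)(=O)c2ccc(C)cc2)[C@@H](c2ccccc2)[C@H](c2ccccc2)N1S(=O)(=O)c1ccc(C)cc1)=C/[C@H](O[Si](C)(C)C(C)(C)C)CC(C)=C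
F6 | step 5 | (2R,3R)-3-[(tert-butyldimethylsilyl)oxy]-5-methyl-2-[(3R)-3-methylhexa-1,5-dien-3-yl]hex-5-enoic acid | OC(=O)[C@@H]([C@H](O[Si](C)(C)C(C)(C)C)CC(C)=C)[C@@](C)(C=C)CC=C
F7 | step 6 | (2R,3R)-3-hydroxy-N-methoxy-N,5-dimethyl-2-[(3R)-3-methylhexa-1,5-dien-3-yl]hex-5-enamide | CON(C)C(=O)[C@@H]([C@H](O)CC(C)=C)[C@@](C)(C=C)CC=C
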